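(The earlier runs and the new flask are simulated on assumed constants.)

The ratio that would decide my next run was the natural logarithm of Q charged over Q left at the last reading, divided by the molarity of Q charged, and I wanted it before choosing between more Q, more Z and more time for the flask.

| flask | Q | Z | remark | time |
|---|---|---|---|---|
| ash | 0.55 M | 2.5 mol% | run made earlier |  |
| larch | 2.2 M | 2.5 mol% | run made earlier |  |
| alder | 1.1 M | 5 mol% | run made earlier |  |
| flask | 1.1 M | 2.5 mol% |  | 80 min |

- ash (time / min: L / %, Q / %): 5.00: 0, 97; 10.0: 6, 95; 20.0: 8, 95; 30.0: 10, 90; 60.0: 11, 88
- larch (time / min: L / %, Q / %): 12.0: 30, 74; 25.0: 39, 62; 40.0: 44, 56; 50.0: 43, 58; 60.0: 44, 55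
- alder (time / min: L / %, Q / %): 12.0: 19, 82; 25.0: 24, 78; 40.0: 25, 76; 50.0: 25, 74; 60.0: 28, 73

(scatter of a reading: 1.5 percentage points)

- the average divides the monomer in chains by the number of chains begun, living and dead together
- steps thought possible: Q + Z -> J + L; Q + J -> L + J; J -> E; 2 Z -> G
- the earlier runs do not show the number of chains; that part of a forecast is a guess

1. average number of monomer units in a chain (chains begun, living or dead) at 80 min
2. part of the Q that has reacted at 80 min

At 2.5 mol% of Z, this ratio read 0.232 /M in the ash run and 0.272 /M in the larch run, although larch held 4.00 times the Q, so I froze their mean at 0.252 /M as the reach, the logarithm of charged over left per molar of Q charged at this loading. Doubling Z in the alder run gave 0.286 /M, just 1.13 times the reach, and Q in the larch run moved by 1 percentage point between 40.0 min and 60.0 min, where a reading scatters by 1.5 points. I therefore left Z and the time as planned, and the reach gave me 24.2% reacted in the flask. I committed to no chain length, since these runs do not show the number of chains.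

The forecast gave 23.5%, a little below mine, and a chain length of 120, noting that “Scaling Q and Z together scales this almost exactly”.

The flask gave 24.9% and 127.

    Q + Z → J + L (k = 0.0140 /M/min)
    Q + J → L + J, rate k2*[J]*[Q] (k = 24.0 /M/min)
    J → E (k = 0.180 /min)
    2 Z → G (k = 11.0 /M/min)

The flask's own reach came to 0.261 /M, and the frozen reach put a neighbouring flask with 2.8 M of Q, at the same loading of Z, at 50.6% reacted, where that flask stands at 52.4%. In the flask, the half-life of Q by the turning of Q into L stood at 76 min after 12.0 min but at 20 h after 80.0 min, long against the 80 min of the run. After 80 min in the flask, Z, the limiting reagent, stood at 1.19% of its charge, while Q stood at 75.1%.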